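**Retrosynthetic overview**
- The target is a depside: O4 of ring B (C1 CO2Me, C2 OH, C3 Me, C4 O-acyl, C5 Me, C6 Me) carries the ring A acyl group (5-chloro-2,4-dihydroxy-3,6-dimethylbenzoyl). The strategy rests on ring B being a resorcinol monoester, with a free, ester-chelated C2–OH and an acylated C4–O on either side of C3.
- Last disconnections: the C3 methyl (from C3–H through a formyl group) and the two ring A phenols (as methoxymethyl ethers).
- Key disconnection: ring B is cut at O–C4, C2–C3 and C1–C2 into CO and an open-chain tertiary 3-aroyloxy-1,4-enyne. Ring B is the only ring built; ring A is bought as methyl 2,4-dihydroxy-3,6-dimethylbenzoate.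
- The enyne ester is cut at its ester C–O bond into the ring A acid chloride and a tertiary propargylic alcohol made from butane-2,3-dione by Wittig olefination and ethynyl Grignard addition.

Key step: step 8

Assumption: the target has no stereocentre and no configurationally fixed axis is specified, so racemic open-chain intermediates are acceptable; butane-2,3-dione, the ylide, ethynylmagnesium bromide, methyl 2,4-dihydroxy-3,6-dimethylbenzoate and CO are taken as purchasable.

Step 1
Reactants: 1 butane-2,3-dione; 2 methyl (triphenylphosphoranylidene)acetate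
Product: 3 methyl (E)-3-methyl-4-oxopent-2-enoate
Conditions: 1 (2 equiv), 2 (1 equiv), CH2Cl2, 0 °C to rt
Reagents that add atoms: none
Why: Wittig olefination with a stabilised ylide, which should react once with the excess symmetrical diketone and give the thermodynamically preferred (E)-alkene with acetyl trans to the ester.

Step 2
Reactants: 3 methyl (E)-3-methyl-4-oxopent-2-enoate; 4 ethynylmagnesium bromide
Product: 5 methyl (E)-4-hydroxy-3,4-dimethylhex-2-en-5-ynoate (racemic)
Conditions: HC≡CMgBr (1.1 equiv), THF, −78 °C; aq. NH4Cl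
Reagents that add atoms: none
Why: Grignard 1,2-addition, in which the alkynylmagnesium reagent should attack the ketone faster than the ester and not add in conjugate fashion at low temperature; the carbinol centre forms as a racemate, which does not matter because this carbon becomes aromatic C5 of ring B.

Step 3
Reactants: 6 methyl 2,4-dihydroxy-3,6-dimethylbenzoate
Product: 7 methyl 5-chloro-2,4-dihydroxy-3,6-dimethylbenzoate
Conditions: SO2Cl2 (1.05 equiv), Et2O, 0 °C to rt
Reagents that add atoms: sulfuryl chloride, O=S(=O)(Cl)Cl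
Why: Electrophilic aromatic chlorination, which can only take place at C5, the single unsubstituted ring carbon, ortho to one hydroxyl and para to the other.

Step 4
Reactants: 7 methyl 5-chloro-2,4-dihydroxy-3,6-dimethylbenzoate
Product: 8 methyl 5-chloro-2,4-bis(methoxymethoxy)-3,6-dimethylbenzoate
Conditions: NaH (2.5 equiv), MeOCH2Cl (2.5 equiv), DMF, 0 °C to rt
Reagents that add atoms: chloromethyl methyl ether, COCCl
Why: Williamson-type O-alkylation (methoxymethyl ether formation), in which NaH should convert both phenols, including the ester-chelated 2-OH, into phenoxides that are captured by the reactive chloromethyl ether.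

Step 5
Reactants: 8 methyl 5-chloro-2,4-bis(methoxymethoxy)-3,6-dimethylbenzoate
Product: 9 5-chloro-2,4-bis(methoxymethoxy)-3,6-dimethylbenzoic acid
Conditions: KOH, DMSO/H2O, 90 °C; then aq. HCl to pH 4, 0 °C
Reagents that add atoms: potassium hydroxide (hydroxide oxygen), [K+].[OH-]
Why: Saponification of a di-ortho-substituted benzoate, for which poorly solvated hydroxide in hot aqueous DMSO should overcome the hindrance while the acetals tolerate base and a brief, cold, mildly acidic work-up.

Step 6
Reactants: 9 5-chloro-2,4-bis(methoxymethoxy)-3,6-dimethylbenzoic acid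
Product: 10 5-chloro-2,4-bis(methoxymethoxy)-3,6-dimethylbenzoyl chloride (crude, used at once)
Conditions: Me2C=C(Cl)NMe2 (1.2 equiv), CH2Cl2, 0 °C to rt; concentrate
Reagents that add atoms: 1-chloro-N,N,2-trimethylprop-1-en-1-amine (Ghosez's reagent), CC(C)=C(Cl)N(C)C
Why: Acid chloride formation with an α-chloroenamine, which proceeds under neutral conditions and releases an amide in place of HCl, so the methoxymethyl ethers should survive.

Step 7
Reactants: 5 methyl (E)-4-hydroxy-3,4-dimethylhex-2-en-5-ynoate; 10 5-chloro-2,4-bis(methoxymethoxy)-3,6-dimethylbenzoyl chloride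
Product: 11 methyl (E)-4-[5-chloro-2,4-bis(methoxymethoxy)-3,6-dimethylbenzoyloxy]-3,4-dimethylhex-2-en-5-ynoate (racemic)
Conditions: 5, LiN(SiMe3)2 (1.05 equiv), THF, −78 °C; then 10 (1.2 equiv), −78 °C to rt
Reagents that add atoms: none
Why: O-acylation of a lithium alkoxide by an aroyl chloride (nucleophilic acyl substitution), in which one equivalent of base should deprotonate only the hydroxyl, the lithium alkoxide is nucleophilic enough for the hindered but alkoxy-activated acyl chloride, and the (E)-geometry keeps the alkoxide from lactonising onto the methyl ester.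

Step 8
Reactants: 11 methyl (E)-4-[5-chloro-2,4-bis(methoxymethoxy)-3,6-dimethylbenzoyloxy]-3,4-dimethylhex-2-en-5-ynoate; 12 carbon monoxide
Product: 13 methyl 4-[5-chloro-2,4-bis(methoxymethoxy)-3,6-dimethylbenzoyloxy]-2-hydroxy-5,6-dimethylbenzoate
Conditions: [RhCl(CO)2]2 (5 mol%), CO (10 atm), ClCH2CH2Cl, 80 °C
Reagents that add atoms: none
Why: Monovalent rhodium binds the terminal alkyne, the ring A ester carbonyl oxygen adds to the internal alkyne carbon and the propargylic C–O bond opens, which shifts the aroyloxy group 1,2 onto the future C4 and leaves a rhodium vinylcarbene at the future C3 (Rautenstrauch-type 1,2-acyloxy migration). The carbene either closes onto the enoate alkene to a rhodacyclohexadiene that inserts CO and reductively eliminates, or takes up CO first to a dienylketene that undergoes 6π ring closure; both paths give the same cyclohexadienone, whose C1–H enolises to the ester-chelated C2 phenol. The closest known reaction is the [RhCl(CO)2]2-catalysed (5+1) cycloaddition of 3-acyloxy-1,4-enynes with CO to resorcinol monoesters, here applied to a tertiary ester with a di-ortho-substituted aroyl group. Ring B closes in a (5+1) mode, CO joining the alkyne terminus (C2–C3) and the enoate α-carbon (C1–C2) while O–C4 forms in the migration; no stereocentre results and the racemic carbinol carbon becomes aromatic C5. The step needs 1,2- instead of 1,3-acyloxy migration, which the unsubstituted alkyne terminus secures, and a cisoid carbene–alkene arrangement, which is reached because the migration is reversible and the (E)-enoate turns only its hydrogen toward the closing bond; the two alkoxy groups ortho and para to the ring A carbonyl make its oxygen a good migrating nucleophile.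

Step 9
Reactants: 13 methyl 4-[5-chloro-2,4-bis(methoxymethoxy)-3,6-dimethylbenzoyloxy]-2-hydroxy-5,6-dimethylbenzoate
Product: 14 methyl 4-[5-chloro-2,4-bis(methoxymethoxy)-3,6-dimethylbenzoyloxy]-3-formyl-2-hydroxy-5,6-dimethylbenzoate
Conditions: MgCl2 (3 equiv), Et3N (4 equiv), (CH2O)n, MeCN, reflux; cold aq. citric acid
Reagents that add atoms: paraformaldehyde (formaldehyde unit), C=O
Why: Magnesium-mediated ortho-formylation of a phenol (Casnati–Skattebøl), in which the magnesium phenoxide delivers formaldehyde to the ortho carbon C3, the only unsubstituted aromatic carbon in the molecule, and a second formaldehyde oxidises the benzylic alkoxide to the aldehyde by hydride transfer.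

Step 10
Reactants: 14 methyl 4-[5-chloro-2,4-bis(methoxymethoxy)-3,6-dimethylbenzoyloxy]-3-formyl-2-hydroxy-5,6-dimethylbenzoate
Product: 16 methyl 4-(5-chloro-2,4-dihydroxy-3,6-dimethylbenzoyloxy)-2-hydroxy-3,5,6-trimethylbenzoate, via ring A bis-phenol aldehyde 15 (not isolated)
Conditions: Et3SiH (6 equiv), CF3CO2H/CH2Cl2 (1:1), 0 °C to rt
Reagents that add atoms: none
Why: Ionic hydrogenation combined with acetal acidolysis, in which CF3CO2H is expected to cleave both methoxymethyl ethers first (the silane reducing the released methoxymethyl cations to dimethyl ether) and the protonated o-hydroxybenzaldehyde is then reduced by silane hydride through the benzylic cation to the methyl group, while the aryl ester, methyl ester and aryl chloride are inert to these conditions.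

**Compound list**
1 | butane-2,3-dione | CC(=O)C(C)=O | starting material
2 | methyl (triphenylphosphoranylidene)acetate | COC(=O)C=P(c1ccccc1)(c1ccccc1)c1ccccc1 | starting material
3 | methyl (E)-3-methyl-4-oxopent-2-enoate | CC(=O)/C(C)=C/C(=O)OC | intermediate
4 | ethynylmagnesium bromide | C#C[Mg]Br | starting material
5 | methyl (E)-4-hydroxy-3,4-dimethylhex-2-en-5-ynoate (racemic) | C#CC(C)(O)/C(C)=C/C(=O)OC | intermediate
6 | methyl 2,4-dihydroxy-3,6-dimethylbenzoate | COC(=O)c1c(C)cc(O)c(C)c1O | starting material
7 | methyl 5-chloro-2,4-dihydroxy-3,6-dimethylbenzoate | COC(=O)c1c(C)c(Cl)c(O)c(C)c1O | intermediate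
8 | methyl 5-chloro-2,4-bis(methoxymethoxy)-3,6-dimethylbenzoate | COC(=O)c1c(C)c(Cl)c(OCOC)c(C)c1OCOC | intermediate
9 | 5-chloro-2,4-bis(methoxymethoxy)-3,6-dimethylbenzoic acid | OC(=O)c1c(C)c(Cl)c(OCOC)c(C)c1OCOC | intermediate
10 | 5-chloro-2,4-bis(methoxymethoxy)-3,6-dimethylbenzoyl chloride | ClC(=O)c1c(C)c(Cl)c(OCOC)c(C)c1OCOC | intermediate
11 | methyl (E)-4-[5-chloro-2,4-bis(methoxymethoxy)-3,6-dimethylbenzoyloxy]-3,4-dimethylhex-2-en-5-ynoate (racemic) | C#CC(C)(OC(=O)c1c(C)c(Cl)c(OCOC)c(C)c1OCOC)/C(C)=C/C(=O)OC | intermediate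
12 | carbon monoxide | [C-]#[O+] | starting material
13 | methyl 4-[5-chloro-2,4-bis(methoxymethoxy)-3,6-dimethylbenzoyloxy]-2-hydroxy-5,6-dimethylbenzoate | COC(=O)c1c(C)c(C)c(OC(=O)c2c(C)c(Cl)c(OCOC)c(C)c2OCOC)cc1O | intermediate
14 | methyl 4-[5-chloro-2,4-bis(methoxymethoxy)-3,6-dimethylbenzoyloxy]-3-formyl-2-hydroxy-5,6-dimethylbenzoate | COC(=O)c1c(C)c(C)c(OC(=O)c2c(C)c(Cl)c(OCOC)c(C)c2OCOC)c(C=O)c1O | intermediate
15 | methyl 4-(5-chloro-2,4-dihydroxy-3,6-dimethylbenzoyloxy)-3-formyl-2-hydroxy-5,6-dimethylbenzoate | COC(=O)c1c(C)c(C)c(OC(=O)c2c(C)c(Cl)c(O)c(C)c2O)c(C=O)c1O | intermediate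
16 | methyl 4-(5-chloro-2,4-dihydroxy-3,6-dimethylbenzoyloxy)-2-hydroxy-3,5,6-trimethylbenzoate (CNP0198502.0) | COC(=O)c1c(C)c(C)c(OC(=O)c2c(C)c(Cl)c(O)c(C)c2O)c(C)c1O | target

Total step count: 10.
Longest linear sequence: 8 steps (6 to 16, steps 3 to 10); the enyne arm (1 to 5) adds two steps and joins at step 7.

**Steps most likely to fail**

1. Step 8. The tertiary ester may prefer the 1,3-shift to an allenyl ester, may ionise with loss of the ring A carboxylate, or its twisted aroyl carbonyl may migrate too slowly, so that no aromatic ring forms. Fallback, setting out from 6 and 10 and coming back at 16: ring B is taken from the commercial benzoate instead of being built. Rieche formylation of 6 (Cl2CHOMe, TiCl4, CH2Cl2) at its only free carbon should give methyl 5-formyl-2,4-dihydroxy-3,6-dimethylbenzoate F1. Ionic hydrogenation (Et3SiH, CF3CO2H) should then give methyl 2,4-dihydroxy-3,5,6-trimethylbenzoate F2. Its more acidic 4-OH, which is not chelated to the ester, is acylated with 10 (K2CO3, acetone) to give methyl 4-[5-chloro-2,4-bis(methoxymethoxy)-3,6-dimethylbenzoyloxy]-2-hydroxy-3,5,6-trimethylbenzoate F3. CF3CO2H/Et3SiH in CH2Cl2 removes both acetals and gives 16.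

2. Step 7. Attack of the tertiary alkoxide on the shielded acyl carbon may be slow, which leaves time for the acid chloride to decay by ring closure of the ortho acetal oxygen onto the acyl carbon and for the alkoxide to add to the enoate. Fallback, setting out from 9 and 5 and coming back at 11: the acyl group is delivered as an unhindered quinoketene. Acid 9 with acetone, (CF3CO)2O and CF3CO2H should lose both acetals and close to 6-chloro-7-hydroxy-2,2,5,8-tetramethyl-4H-1,3-benzodioxin-4-one F4. MeOCH2Cl/iPr2NEt protects the 7-OH to give 6-chloro-7-(methoxymethoxy)-2,2,5,8-tetramethyl-4H-1,3-benzodioxin-4-one F5. Irradiation at 300 nm in CH2Cl2 in the presence of alcohol 5 expels acetone, and the ketene is trapped by the tertiary alcohol to give methyl (E)-4-[5-chloro-2-hydroxy-4-(methoxymethoxy)-3,6-dimethylbenzoyloxy]-3,4-dimethylhex-2-en-5-ynoate F6. NaH/MeOCH2Cl in DMF at 0 °C protects the chelated phenol and returns 11.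

3. Step 9. Formylation may not turn over at C3, because the phenoxide is held in the chelate with the C1 ester and is flanked by the bulky aroyloxy group, or the basic magnesium alkoxides may cleave the depside ester. Fallback, setting out from 13 and coming back at 16: the methyl group is brought in by cross-coupling. NBS (cat. iPr2NH, CH2Cl2, 0 °C) should brominate the only free carbon to give methyl 3-bromo-4-[5-chloro-2,4-bis(methoxymethoxy)-3,6-dimethylbenzoyloxy]-2-hydroxy-5,6-dimethylbenzoate F7. Suzuki methylation (trimethylboroxine, PdCl2(dppf), K3PO4, dioxane, 90 °C) should give methyl 4-[5-chloro-2,4-bis(methoxymethoxy)-3,6-dimethylbenzoyloxy]-2-hydroxy-3,5,6-trimethylbenzoate F3, the same compound that the fallback for step 8 passes through. CF3CO2H/Et3SiH in CH2Cl2 then gives 16.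

**Further compounds**
F1 | step 8 | methyl 5-formyl-2,4-dihydroxy-3,6-dimethylbenzoate | COC(=O)c1c(C)c(C=O)c(O)c(C)c1O
F2 | step 8 | methyl 2,4-dihydroxy-3,5,6-trimethylbenzoate | COC(=O)c1c(C)c(C)c(O)c(C)c1O
F3 | step 8 | methyl 4-[5-chloro-2,4-bis(methoxymethoxy)-3,6-dimethylbenzoyloxy]-2-hydroxy-3,5,6-trimethylbenzoate | COC(=O)c1c(C)c(C)c(OC(=O)c2c(C)c(Cl)c(OCOC)c(C)c2OCOC)c(C)c1O
F4 | step 7 | 6-chloro-7-hydroxy-2,2,5,8-tetramethyl-4H-1,3-benzodioxin-4-one | CC1(C)OC(=O)c2c(C)c(Cl)c(O)c(C)c2O1
F5 | step 7 | 6-chloro-7-(methoxymethoxy)-2,2,5,8-tetramethyl-4H-1,3-benzodioxin-4-one | CC1(C)OC(=O)c2c(C)c(Cl)c(OCOC)c(C)c2O1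
F6 | step 7 | methyl (E)-4-[5-chloro-2-hydroxy-4-(methoxymethoxy)-3,6-dimethylbenzoyloxy]-3,4-dimethylhex-2-en-5-ynoate (racemic) | C#CC(C)(OC(=O)c1c(C)c(Cl)c(OCOC)c(C)c1O)/C(C)=C/C(=O)OC
F7 | step 9 | methyl 3-bromo-4-[5-chloro-2,4-bis(methoxymethoxy)-3,6-dimethylbenzoyloxy]-2-hydroxy-5,6-dimethylbenzoate | COC(=O)c1c(C)c(C)c(OC(=O)c2c(C)c(Cl)c(OCOC)c(C)c2OCOC)c(Br)c1O
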